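Start with an easy step: take the natural logarithm of each violet X reading as a fall from the charge, because a catalyst working pseudo-first-order in X draws a straight line that way.

| setting | violet | flask |
|---|---|---|
| X | 20 mM | 10 mM |
| Z | 0.02 mol% | 0.02 mol% |
| remark | run made earlier |  |
| time |  | 50 min |

violet run (percent of the X charged)

| time / min | X / % | L / % |
|---|---|---|
| 0.250 | 93.6 | 5.1 |
| 0.833 | 81.7 | 16.0 |
| 1.33 | 73.4 | 25.1 |
| 2.00 | 63.7 | 35.9 |
| 3.00 | 50.6 | 45.2 |
| 4.00 | 41.6 | 55.7 |
| 5.00 | 36.9 | 63.3 |

(standard deviation of a reading: 1 percentage point)

- candidate steps: X + Z -> L + Z; Z -> Q; X -> G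
- no earlier run changes the charge of Z; that part of a forecast is a guess

* amount of X in percent of the X charged, at 5.0 min, 15 min, 30 min and 50 min

You see the violet log-fall climb at 0.243 min⁻¹ early on, but at 0.120 min⁻¹ between the last two readings. If Z is dying, the slope decays by about 0.173 min⁻¹, a reading with the scatter behind it. A decaying slope adds up to a finite total. Carried back to the start, it gives the reach, the total log-fall a charge of Z can buy before it dies: 1.51 for the violet run.

Now my own bracket. If X enters at first order, log-fall follows the concentration of Z, which in the flask is half the violet one, so the reach halves and X stops near 47.0%. If X enters at zero order, percent fall follows the loading, which is the same, so the flask copies the violet run and X stops near 22.1%. At 5.0 min the same two ends give 60.7% and 36.9%.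

The forecast gives 60%, 34%, 24% and 22%, and says “X plateaus as the catalyst dies”. Its first value lies near the upper end of the bracket, its last near the lower end.

The flask gives 46.1%, 32.2%, 29.4% and 27.0%.

    X + Z → L + Z, rate k1*[X]^2.5*[Z]/(1 + ([X]/Kh1)^2.5) (4.10 mM, k = 1.80 × 10⁷ L²·⁵ mol⁻²·⁵ s⁻¹)
    Z → Q (k = 0.00400 s⁻¹)
    X → G (k = 7.10 × 10⁻⁵ s⁻¹)

The flask's log-fall at 50 min is 1.31, inside the bracket, and X flattens with Z down to 0.248% of its charge by 25.0 min. The loss of Z together with the short time holds X up: without Z → Q the flask ends at 3.20%, and ten times the time gives 3.97%. The simulated flask with twice the Z has the violet concentration of Z and double its loading, so the first-order end of the bracket stops X near 22.1%, while the zero-order end reckons a percent fall of 156%, past the charge, which takes that end down to nil; that flask holds 12.8%.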